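**Retrosynthetic overview**

1. The target is an oxolane (O1, C2H2, C3, C4, C5) with CH(OH)Ar′ on C3, CH2OH on C4 and Ar on C5. The CH2OH oxygen and the carbinol oxygen are 1,4-related across the C3–C4 bond, so one SiMe2 unit (C–Si to the CH2 carbon, O–Si to the carbinol oxygen) closes a six-membered 1,2-oxasilinane trans-fused to C3–C4. This feature makes the key step possible; the target is the Tamao oxidation product of that Si-bridged oxolane.
2. The oxolane O1–C2 bond is cut next (cyclodehydration of a 1,4-diol), which leads back to a γ-lactone whose carbonyl carbon is the future C2.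
3. Key disconnection: the bond from the lactone α-carbon (future C3) to the carbinol carbon, together with the silylmethyl group on the β-carbon (future C4). This is a three-component conjugate addition–aldol reaction of an (R)-γ-aryl butenolide, a silylmethyl Grignard reagent and 3,4-dimethoxybenzaldehyde, in which silicon ring closure funnels the carbinol epimers of a reversible aldol into one.
4. The butenolide comes from 3,4,5-trimethoxybenzaldehyde and methyl propiolate (asymmetric alkynylation, semihydrogenation, lactonisation).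
5. Ring order: lactone (step 2), oxasilinane (step 3), lactone opened (step 4), oxolane (step 5), oxasilinane removed (step 6).

Key step: step 3

Remark: the ProPhenol enantiomer in step 1 is defined by its outcome (acetylide delivery to the Re face of the aldehyde); the other ligand enantiomer would give the enantiomeric series.

**Route**

Step 1
Reactants: 1 3,4,5-trimethoxybenzaldehyde; 2 methyl propiolate
Product: 3 methyl (S)-4-hydroxy-4-(3,4,5-trimethoxyphenyl)but-2-ynoate
Conditions: ProPhenol ligand (10 mol%, Re-face-selective enantiomer), Me2Zn (3 equiv), PhMe, 4 °C; aq NH4Cl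
Reagents that add atoms: none
Why: Zinc–ProPhenol catalysed asymmetric alkynylation of an aryl aldehyde, in which the dinuclear zinc catalyst should deliver the zinc acetylide of 2 to the Re face of 1 and so set the centre that becomes C5 of the oxolane.

Step 2
Reactants: 3 methyl (S)-4-hydroxy-4-(3,4,5-trimethoxyphenyl)but-2-ynoate
Product: 5 (R)-5-(3,4,5-trimethoxyphenyl)furan-2(5H)-one, via (Z)-hydroxy enoate 4 (not isolated)
Conditions: H2 (1 atm), Lindlar catalyst, quinoline, EtOAc, 23 °C; then PPTS (cat.), CH2Cl2, 23 °C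
Reagents that add atoms: none
Why: Lindlar semihydrogenation should give the (Z)-γ-hydroxy enoate, which lactonises with loss of methanol; the stereocentre is untouched (the descriptor changes from S to R only through the CIP ranking).

Step 3
Reactants: 5 (R)-5-(3,4,5-trimethoxyphenyl)furan-2(5H)-one; 6 (chloromethyl)(isopropoxy)dimethylsilane; 7 3,4-dimethoxybenzaldehyde
Product: 11 (1R,3aS,4S,7aR)-4-(3,4-dimethoxyphenyl)-6,6-dimethyl-1-(3,4,5-trimethoxyphenyl)hexahydrofuro[3,4-d][1,2]oxasilin-3-one, via Grignard reagent 8 (not isolated), via magnesium enolate 9 (not isolated), via magnesium aldolate 10 (not isolated)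
Conditions: 6, Mg, THF, 23 °C; then 5, CuBr·SMe2 (10 mol%), THF, −78 °C; then 7, −78 → 23 °C, 12 h; aq NH4Cl
Reagents that add atoms: none
Why: Proposed new method: Cu-catalysed 1,4-addition of 8 to 5 should occur on the face opposite the C5 aryl group and give enolate 9 (this sets the lactone β-carbon), 9 should add to 7 on the face opposite the new silylmethyl arm (this sets the α-carbon, trans), and aldolate 10 forms as both carbinol epimers, which interconvert by retro-aldol/aldol because aldolates of the electron-rich aldehyde 7 revert easily. The aldolate oxygen then displaces isopropoxide from the tethered silicon (6-exo-tet at Si) and closes the 1,2-oxasilinane trans-fused to the lactone; alkoxide exchange at silicon is itself reversible, so the ring closure is a thermodynamic sink and not a kinetic trap. In the chair of this trans-fused ring only the S carbinol epimer places the 3,4-dimethoxyphenyl group equatorial (the R epimer needs it axial, syn to a Si–CH3 group), so the epimer mixture should be funnelled into 11; this tether control sets the carbinol centre. The closest known reaction types are the three-component conjugate addition–aldol reaction of butenolides, the Cu-catalysed conjugate addition of the (isopropoxydimethylsilyl)methyl Grignard reagent as a hydroxymethyl anion equivalent, and alkoxide exchange at alkoxysilanes; new is their combination into a silicon-templated, stereoconvergent aldol. The step needs 1,4-addition to outrun γ-deprotonation of 5 (Cu catalysis at −78 °C) and needs silylation to be slower than aldolate equilibration (bulky OiPr on silicon, chelated magnesium aldolate).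

Step 4
Reactants: 11 (1R,3aS,4S,7aR)-4-(3,4-dimethoxyphenyl)-6,6-dimethyl-1-(3,4,5-trimethoxyphenyl)hexahydrofuro[3,4-d][1,2]oxasilin-3-one
Product: 12 (R)-[(4R,5R,6S)-6-(3,4-dimethoxyphenyl)-5-(hydroxymethyl)-2,2-dimethyl-1,2-oxasilinan-4-yl](3,4,5-trimethoxyphenyl)methanol
Conditions: DIBAL-H (4 equiv), CH2Cl2, −78 → 0 °C; aq Rochelle salt
Reagents that add atoms: none
Why: Aluminium hydride reduction of a γ-lactone to the 1,4-diol, in which the silylated aldol oxygen cannot undergo retro-aldol, the weakly nucleophilic aluminium alkoxides should leave the silyl ether in place, and no stereocentre is involved.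

Step 5
Reactants: 12 (R)-[(4R,5R,6S)-6-(3,4-dimethoxyphenyl)-5-(hydroxymethyl)-2,2-dimethyl-1,2-oxasilinan-4-yl](3,4,5-trimethoxyphenyl)methanol
Product: 13 (1R,3aR,4S,7aR)-4-(3,4-dimethoxyphenyl)-6,6-dimethyl-1-(3,4,5-trimethoxyphenyl)hexahydrofuro[3,4-d][1,2]oxasiline
Conditions: PPh3, DIAD, THF, 0 → 23 °C
Reagents that add atoms: none
Why: Mitsunobu cyclodehydration of a 1,4-diol, in which the primary hydroxyl should be activated as the alkoxyphosphonium ion and displaced by the benzylic hydroxyl (5-exo-tet), so the benzylic centre keeps its configuration and the other carbinol oxygen stays masked by silicon.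

Step 6
Reactants: 13 (1R,3aR,4S,7aR)-4-(3,4-dimethoxyphenyl)-6,6-dimethyl-1-(3,4,5-trimethoxyphenyl)hexahydrofuro[3,4-d][1,2]oxasiline
Product: 14 (S)-(3,4-dimethoxyphenyl)[(3R,4S,5R)-4-(hydroxymethyl)-5-(3,4,5-trimethoxyphenyl)oxolan-3-yl]methanol
Conditions: 30% aq H2O2, KF, KHCO3, THF/MeOH (1:1), 23 → 40 °C
Reagents that add atoms: hydrogen peroxide, OO
Why: Tamao oxidation of a cyclic alkoxysilane, which should convert the CH2–Si bond into CH2–OH and cleave the Si–O bond to free the benzylic alcohol with its configuration unchanged.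

**Compound list**

1 | 3,4,5-trimethoxybenzaldehyde | COc1cc(C=O)cc(OC)c1OC | starting material
2 | methyl propiolate | C#CC(=O)OC | starting material
3 | methyl (S)-4-hydroxy-4-(3,4,5-trimethoxyphenyl)but-2-ynoate | COC(=O)C#C[C@@H](O)c1cc(OC)c(OC)c(OC)c1 | intermediate
4 | methyl (R,Z)-4-hydroxy-4-(3,4,5-trimethoxyphenyl)but-2-enoate | COC(=O)/C=C\[C@@H](O)c1cc(OC)c(OC)c(OC)c1 | intermediate
5 | (R)-5-(3,4,5-trimethoxyphenyl)furan-2(5H)-one | O=C1C=C[C@H](c2cc(OC)c(OC)c(OC)c2)O1 | intermediate
6 | (chloromethyl)(isopropoxy)dimethylsilane | CC(C)O[Si](C)(C)CCl | starting material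
7 | 3,4-dimethoxybenzaldehyde | COc1ccc(C=O)cc1OC | starting material
8 | [(isopropoxydimethylsilyl)methyl]magnesium chloride | CC(C)O[Si](C)(C)C[Mg]Cl | intermediate
9 | chloromagnesium (4R,5R)-4-{[isopropoxy(dimethyl)silyl]methyl}-5-(3,4,5-trimethoxyphenyl)-4,5-dihydrofuran-2-olate (silylmethyl trans to aryl) | Cl[Mg]OC1=C[C@@H](C[Si](C)(C)OC(C)C)[C@H](c2cc(OC)c(OC)c(OC)c2)O1 | intermediate
10 | chloromagnesium (S)-(3,4-dimethoxyphenyl)[(3S,4R,5R)-4-{[isopropoxy(dimethyl)silyl]methyl}-2-oxo-5-(3,4,5-trimethoxyphenyl)oxolan-3-yl]methanolate (productive carbinol epimer drawn; it equilibrates with its epimer) | COc1ccc([C@@H](O[Mg]Cl)[C@H]2C(=O)O[C@@H](c3cc(OC)c(OC)c(OC)c3)[C@@H]2C[Si](C)(C)OC(C)C)cc1OC | intermediate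
11 | (1R,3aS,4S,7aR)-4-(3,4-dimethoxyphenyl)-6,6-dimethyl-1-(3,4,5-trimethoxyphenyl)hexahydrofuro[3,4-d][1,2]oxasilin-3-one (γ-lactone trans-fused at its α,β-bond to a 2,2-dimethyl-1,2-oxasilinane; aryl on the O-bearing carbon equatorial) | COc1ccc([C@H]2O[Si](C)(C)C[C@H]3[C@H](c4cc(OC)c(OC)c(OC)c4)OC(=O)[C@H]23)cc1OC | intermediate
12 | (R)-[(4R,5R,6S)-6-(3,4-dimethoxyphenyl)-5-(hydroxymethyl)-2,2-dimethyl-1,2-oxasilinan-4-yl](3,4,5-trimethoxyphenyl)methanol | COc1ccc([C@H]2O[Si](C)(C)C[C@@H]([C@@H](O)c3cc(OC)c(OC)c(OC)c3)[C@@H]2CO)cc1OC | intermediate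
13 | (1R,3aR,4S,7aR)-4-(3,4-dimethoxyphenyl)-6,6-dimethyl-1-(3,4,5-trimethoxyphenyl)hexahydrofuro[3,4-d][1,2]oxasiline (oxolane trans-fused to the oxasilinane) | COc1ccc([C@H]2O[Si](C)(C)C[C@H]3[C@H](c4cc(OC)c(OC)c(OC)c4)OC[C@H]23)cc1OC | intermediate
14 | (S)-(3,4-dimethoxyphenyl)[(3R,4S,5R)-4-(hydroxymethyl)-5-(3,4,5-trimethoxyphenyl)oxolan-3-yl]methanol | COc1ccc([C@@H](O)[C@H]2CO[C@@H](c3cc(OC)c(OC)c(OC)c3)[C@@H]2CO)cc1OC | target

**Step count and risks**

Total steps: 6. Longest linear sequence: 6 steps (1 → 3 → 5 → 11 → 12 → 13 → 14).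

Step 3 (bears the new-method label). The silicon ring closure may be faster or slower than assumed, so that the carbinol epimers are trapped kinetically instead of being funnelled. The aldolate may also be lost by β-elimination during the equilibration, or 5 may be deprotonated at its γ-position (racemisation) before conjugate addition. The fallback sets out from 5 and comes back at 11, using known chemistry only. Cu-catalysed conjugate addition of 8 to 5 with a protic quench should give the trans lactone (4R,5R)-4-{[isopropoxy(dimethyl)silyl]methyl}-5-(3,4,5-trimethoxyphenyl)oxolan-2-one F1. Its lithium enolate (LiHMDS, 2 equiv, THF, −78 °C) is C-acylated with 3,4-dimethoxybenzoyl chloride (Claisen acylation) to the β-keto lactone (3S,4R,5R)-3-(3,4-dimethoxybenzoyl)-4-{[isopropoxy(dimethyl)silyl]methyl}-5-(3,4,5-trimethoxyphenyl)oxolan-2-one F2, whose acidic C3 settles trans. Chelation-controlled reduction (Zn(BH4)2, Et2O, −20 °C) delivers hydride to the ketone face opposite the ring and should give the syn hydroxy lactone (3S,4R,5R)-3-[(S)-(3,4-dimethoxyphenyl)(hydroxy)methyl]-4-{[isopropoxy(dimethyl)silyl]methyl}-5-(3,4,5-trimethoxyphenyl)oxolan-2-one F3. PPTS (cat.) in toluene then closes the oxasilinane to 11.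

Step 5. The benzylic hydroxyl may be activated instead of the primary one (ionisation, elimination or inversion at the benzylic carbon), or the silyl group may migrate to the primary oxygen during steps 4 and 5 so that the wrong oxygen is free. The fallback sets out from 11 and comes back at 13 without opening the five-membered ring. Partial reduction (DIBAL-H, 1.1 equiv, CH2Cl2, −78 °C) should stop at the lactol (1R,3aS,4S,7aR)-4-(3,4-dimethoxyphenyl)-6,6-dimethyl-1-(3,4,5-trimethoxyphenyl)hexahydrofuro[3,4-d][1,2]oxasilin-3-ol F4 (both anomers). Ionic hydrogenation of its oxocarbenium ion (Et3SiH, BF3·OEt2, CH2Cl2, −78 °C) should then give 13.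

Step 1. Facial discrimination may be insufficient in the acetylide addition to the electron-rich, slowly reacting aldehyde, with competing uncatalysed transfer. The fallback sets out from 1 and comes back at 5, with the stereocentre set by ketone reduction instead of C–C bond formation. Stetter reaction of 1 with methyl acrylate (thiazolium salt, Et3N, EtOH, 80 °C) should give methyl 4-oxo-4-(3,4,5-trimethoxyphenyl)butanoate F5. Noyori transfer hydrogenation (RuCl(p-cymene)[(R,R)-TsDPEN], HCO2H/Et3N), by analogy with aryl methyl ketones, should give methyl (R)-4-hydroxy-4-(3,4,5-trimethoxyphenyl)butanoate F6, which lactonises (TsOH cat.) to (R)-5-(3,4,5-trimethoxyphenyl)oxolan-2-one F7. α-Selenation (LDA, PhSeBr, THF, −78 °C) gives (5R)-3-(phenylselanyl)-5-(3,4,5-trimethoxyphenyl)oxolan-2-one F8, and selenoxide syn-elimination (H2O2, CH2Cl2, 0 °C) returns 5.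

Further compounds
F1 | step 3 | (4R,5R)-4-{[isopropoxy(dimethyl)silyl]methyl}-5-(3,4,5-trimethoxyphenyl)oxolan-2-one | O=C1C[C@@H](C[Si](C)(C)OC(C)C)[C@H](c2cc(OC)c(OC)c(OC)c2)O1
F2 | step 3 | (3S,4R,5R)-3-(3,4-dimethoxybenzoyl)-4-{[isopropoxy(dimethyl)silyl]methyl}-5-(3,4,5-trimethoxyphenyl)oxolan-2-one | COc1ccc(C(=O)[C@H]2C(=O)O[C@@H](c3cc(OC)c(OC)c(OC)c3)[C@@H]2C[Si](C)(C)OC(C)C)cc1OC
F3 | step 3 | (3S,4R,5R)-3-[(S)-(3,4-dimethoxyphenyl)(hydroxy)methyl]-4-{[isopropoxy(dimethyl)silyl]methyl}-5-(3,4,5-trimethoxyphenyl)oxolan-2-one | COc1ccc([C@@H](O)[C@H]2C(=O)O[C@@H](c3cc(OC)c(OC)c(OC)c3)[C@@H]2C[Si](C)(C)OC(C)C)cc1OC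
F4 | step 5 | (1R,3aS,4S,7aR)-4-(3,4-dimethoxyphenyl)-6,6-dimethyl-1-(3,4,5-trimethoxyphenyl)hexahydrofuro[3,4-d][1,2]oxasilin-3-ol (both anomers) | COc1ccc([C@H]2O[Si](C)(C)C[C@H]3[C@H](c4cc(OC)c(OC)c(OC)c4)OC(O)[C@H]23)cc1OC
F5 | step 1 | methyl 4-oxo-4-(3,4,5-trimethoxyphenyl)butanoate | COC(=O)CCC(=O)c1cc(OC)c(OC)c(OC)c1
F6 | step 1 | methyl (R)-4-hydroxy-4-(3,4,5-trimethoxyphenyl)butanoate | COC(=O)CC[C@@H](O)c1cc(OC)c(OC)c(OC)c1
F7 | step 1 | (R)-5-(3,4,5-trimethoxyphenyl)oxolan-2-one | O=C1CC[C@H](c2cc(OC)c(OC)c(OC)c2)O1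
F8 | step 1 | (5R)-3-(phenylselanyl)-5-(3,4,5-trimethoxyphenyl)oxolan-2-one (both C3 epimers) | O=C1C([Se]c2ccccc2)C[C@H](c3cc(OC)c(OC)c(OC)c3)O1
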